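**Plan**

1. Retrosynthesis: the enone Cα=Cβ bond is cut first (Claisen–Schmidt), giving the ring A methyl ketone and a 2,3-dihydrobenzofuran-5-carbaldehyde. The formyl–C5 bond leads back to an aryl bromide, the C3–O bond to a C3–acetyl bond (Baeyer–Villiger) and on to a C3 ester, and the C2–C3 bond of ring C to a diazo ester. Last come the ArO–CH2 bond (epoxide opening) and the C3'–prenyl bond of ring A.
2. Enabling feature: in the five-membered ring C (O1, C2, C3, C3a, C7a), C3 is benzylic to ring B and C2 carries the ring oxygen O1. C2–C3 is therefore the bond that forms when a carbene on the benzylic carbon inserts into the O–CH2 group of the ortho aryl alkyl ether.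
3. Forward order: ring B is brominated, etherified and converted to the diazo ester; ring C closes in step 5; the C3 ester is epimerised, changed into the methyl ketone and oxidised to the acetate; the bromide becomes the aldehyde, which is condensed with the allyl-protected ring A ketone; desilylation and deallylation finish.
4. Stereochemistry: C2 (R) comes from the chiral dirhodium catalyst in the insertion. C3 (R) comes from equilibration of the cis ester to trans followed by Baeyer–Villiger migration with retention. The E alkene comes from the E1cB dehydration of the aldol.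
5. Protecting groups: TES on the tertiary alcohol and allyl on the 4'-phenol are removed by fluoride and by zerovalent palladium, so that no acid meets the benzylic C3 alcohol, which could ionise and dehydrate to the benzofuran.

Key step: step 5

Assumption: Rh2(S-PTTL)4, dirhodium tetrakis[N-phthaloyl-(S)-tert-leucinate], is taken to give the 2R configuration with this alkyl ether. If a trial run shows the opposite sense, the mirror-image catalyst Rh2(R-PTTL)4 is used and nothing else changes.

**Route**

Step 1
Reactants: 1 methyl 2-(2-hydroxyphenyl)acetate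
Product: 2 methyl 2-(5-bromo-2-hydroxyphenyl)acetate
Conditions: NBS (1.0 equiv), MeCN, 0 °C to rt
Reagents that add atoms: N-bromosuccinimide, O=C1CCC(=O)N1Br
Why: Electrophilic aromatic bromination of a phenol by NBS in acetonitrile is para-selective, and the position para to the hydroxyl (the future C5) is free, while the arylacetate side chain is untouched under these polar, non-radical conditions.

Step 2
Reactants: 2 methyl 2-(5-bromo-2-hydroxyphenyl)acetate; 3 2,2-dimethyloxirane
Product: 4 methyl 2-[5-bromo-2-(2-hydroxy-2-methylpropoxy)phenyl]acetate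
Conditions: K2CO3 (1.0 equiv), DMF, 80 °C, sealed tube
Reagents that add atoms: none
Why: Base-mediated epoxide opening (SN2) by the phenoxide takes place at the unsubstituted CH2 of the oxirane and so should give the aryl ether carrying the tertiary alcohol, a standard way to put this side chain on phenols that bear esters.

Step 3
Reactants: 4 methyl 2-[5-bromo-2-(2-hydroxy-2-methylpropoxy)phenyl]acetate
Product: 5 methyl 2-[5-bromo-2-(2-methyl-2-triethylsilyloxypropoxy)phenyl]acetate
Conditions: TESOTf (1.3 equiv), 2,6-lutidine, CH2Cl2, −78 to 0 °C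
Reagents that add atoms: triethylsilyl trifluoromethanesulfonate, CC[Si](CC)(CC)OS(=O)(=O)C(F)(F)F
Why: Silylation of the hindered tertiary alcohol with the silyl triflate and 2,6-lutidine is fast at low temperature and leaves the ester alone, and the TES ether removes the O–H bond that would capture the carbene in step 5 and blocks lactonisation onto the cis ester in step 6.

Step 4
Reactants: 5 methyl 2-[5-bromo-2-(2-methyl-2-triethylsilyloxypropoxy)phenyl]acetate
Product: 6 methyl 2-[5-bromo-2-(2-methyl-2-triethylsilyloxypropoxy)phenyl]-2-diazoacetate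
Conditions: p-ABSA (1.3 equiv), DBU (1.5 equiv), MeCN, 0 °C to rt
Reagents that add atoms: 4-acetamidobenzenesulfonyl azide, CC(=O)Nc1ccc(cc1)S(=O)(=O)N=[N+]=[N-]
Why: Regitz diazo transfer from the sulfonyl azide to the DBU-generated enolate of the arylacetate is the usual preparation of aryldiazoacetates, and the silyl ether and the aryl bromide are inert to it.

Step 5
Reactants: 6 methyl 2-[5-bromo-2-(2-methyl-2-triethylsilyloxypropoxy)phenyl]-2-diazoacetate
Product: 7 methyl (2R,3S)-5-bromo-2-[2-(triethylsilyloxy)propan-2-yl]-2,3-dihydro-1-benzofuran-3-carboxylate (cis)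
Conditions: Rh2(S-PTTL)4 (1–2 mol%), toluene, −40 to 0 °C, slow addition of 6
Reagents that add atoms: none
Why: The dimer of divalent rhodium takes dinitrogen out of 6, and the metal-bound donor/acceptor carbene inserts into a C–H bond of the ArO–CH2 group through a concerted, asynchronous three-centre transition state with hydride-like transfer to the carbene carbon. The closest known reaction type is the dirhodium tetracarboxylate-catalysed enantioselective intramolecular 1,5 C–H insertion of 2-alkoxyphenyl diazoacetates, which gives cis-2-substituted 2,3-dihydrobenzofuran-3-carboxylates. Ring C closes by 1,5-insertion, that is by C–C bond formation between the carbene carbon (C3) and the ether carbon five atoms away (C2), the only ring size the tether allows. C2 is set by the chiral carboxylate pocket, which selects one of the two enantiotopic methylene hydrogens, and C3 by the geometry of the insertion transition state, which places the ester and the C2 substituent cis. The step needs site selectivity and chemoselectivity: the ether oxygen activates the only CH2 that stands in a 1,5 relationship, the methyl and ethyl C–H bonds are unactivated and out of reach, the TES group shuts off O–H insertion, and slow addition at low temperature holds back carbene dimerisation.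

Step 6
Reactants: 7 methyl (2R,3S)-5-bromo-2-[2-(triethylsilyloxy)propan-2-yl]-2,3-dihydro-1-benzofuran-3-carboxylate
Product: 8 methyl (2R,3R)-5-bromo-2-[2-(triethylsilyloxy)propan-2-yl]-2,3-dihydro-1-benzofuran-3-carboxylate (trans)
Conditions: NaOMe (0.3 equiv), MeOH, 0 °C to rt
Reagents that add atoms: none
Why: Base-mediated epimerisation through the ester enolate should move the ester to the face opposite the bulky C2 substituent (thermodynamic trans isomer, C3 now R), while C2 is untouched because ring opening by expulsion of the aryloxide would be the reverse of a 5-endo-trig closure and is stereoelectronically disfavoured.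

Step 7
Reactants: 8 methyl (2R,3R)-5-bromo-2-[2-(triethylsilyloxy)propan-2-yl]-2,3-dihydro-1-benzofuran-3-carboxylate
Product: 10 1-[(2R,3R)-5-bromo-2-[2-(triethylsilyloxy)propan-2-yl]-2,3-dihydro-1-benzofuran-3-yl]ethanone, via Weinreb amide 9 (not isolated)
Conditions: MeNHOMe·HCl (1.6 equiv), i-PrMgCl (3.2 equiv), THF, −20 to 0 °C; then MeMgBr (3 equiv), 0 °C to rt; aqueous NH4Cl
Reagents that add atoms: N,O-dimethylhydroxylamine hydrochloride, CNOC.Cl (its atoms stay only in 9); methylmagnesium bromide, C[Mg]Br
Why: The magnesium amide of N,O-dimethylhydroxylamine converts the ester into the Weinreb amide and MeMgBr then adds only once because the magnesium chelate of the tetrahedral adduct survives until work-up (Weinreb ketone synthesis), the aryl bromide not exchanging with Grignard reagents at these temperatures and the trans arrangement being the stable one even if C3 is enolised.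

Step 8
Reactants: 10 1-[(2R,3R)-5-bromo-2-[2-(triethylsilyloxy)propan-2-yl]-2,3-dihydro-1-benzofuran-3-yl]ethanone
Product: 11 (2R,3R)-5-bromo-2-[2-(triethylsilyloxy)propan-2-yl]-2,3-dihydro-1-benzofuran-3-yl acetate
Conditions: mCPBA (2 equiv), Na2HPO4, CH2Cl2, 0 °C to rt
Reagents that add atoms: 3-chloroperoxybenzoic acid, OOC(=O)c1cccc(Cl)c1
Why: In the Baeyer–Villiger oxidation the secondary benzylic C3 migrates in preference to methyl and does so with retention of configuration, so the C3–O bond should form trans to the C2 substituent (C3 R), the buffered peracid leaving the silyl ether and the bromoarene intact.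

Step 9
Reactants: 11 (2R,3R)-5-bromo-2-[2-(triethylsilyloxy)propan-2-yl]-2,3-dihydro-1-benzofuran-3-yl acetate
Product: 12 (2R,3R)-5-bromo-2-[2-(triethylsilyloxy)propan-2-yl]-2,3-dihydro-1-benzofuran-3-ol
Conditions: K2CO3 (0.2 equiv), MeOH, 0 °C to rt
Reagents that add atoms: none
Why: Carbonate-catalysed transesterification with methanol removes the acetate, and neither the tertiary TES ether nor the aryl bromide reacts under these mild basic conditions.

Step 10
Reactants: 12 (2R,3R)-5-bromo-2-[2-(triethylsilyloxy)propan-2-yl]-2,3-dihydro-1-benzofuran-3-ol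
Product: 14 (2R,3R)-3-hydroxy-2-[2-(triethylsilyloxy)propan-2-yl]-2,3-dihydro-1-benzofuran-5-carbaldehyde, via dilithiated alkoxide 13 (not isolated)
Conditions: n-BuLi (2.3 equiv), THF, −78 °C; then DMF (4 equiv), −78 to 0 °C; aqueous NH4Cl
Reagents that add atoms: N,N-dimethylformamide, CN(C)C=O; n-butyllithium, [Li]CCCC (its lithium stays only in 13)
Why: The first equivalent of n-BuLi turns the hydroxyl into its lithium alkoxide, which serves as protection in the flask, the second effects bromine–lithium exchange, and the aryllithium is formylated by DMF (Bouveault formylation) without touching either stereocentre.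

Step 11
Reactants: 15 1-(2,4-dihydroxyphenyl)ethanone (2,4-dihydroxyacetophenone); 16 1-bromo-3-methylbut-2-ene (prenyl bromide)
Product: 17 1-[2,4-dihydroxy-3-(3-methylbut-2-en-1-yl)phenyl]ethanone
Conditions: KOH (10% aqueous), 0 °C to rt
Reagents that add atoms: none
Why: C-alkylation of the resorcinol-type phenoxide in aqueous KOH takes place mainly at C3, the carbon flanked by both oxygens, as is known for the nuclear prenylation of 2,4-dihydroxyacetophenone, and the C5 and O-alkylated isomers are removed by chromatography.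

Step 12
Reactants: 17 1-[2,4-dihydroxy-3-(3-methylbut-2-en-1-yl)phenyl]ethanone
Product: 18 1-[2-hydroxy-3-(3-methylbut-2-en-1-yl)-4-(prop-2-en-1-yloxy)phenyl]ethanone
Conditions: allyl bromide (1.1 equiv), K2CO3 (1.5 equiv), acetone, reflux
Reagents that add atoms: allyl bromide (3-bromoprop-1-ene), C=CCBr
Why: Williamson etherification is selective for the 4-hydroxyl because the 2-hydroxyl is tied up in a hydrogen bond to the acetyl carbonyl and is much less nucleophilic.

Step 13
Reactants: 14 (2R,3R)-3-hydroxy-2-[2-(triethylsilyloxy)propan-2-yl]-2,3-dihydro-1-benzofuran-5-carbaldehyde; 18 1-[2-hydroxy-3-(3-methylbut-2-en-1-yl)-4-(prop-2-en-1-yloxy)phenyl]ethanone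
Product: 20 (E)-1-[2-hydroxy-3-(3-methylbut-2-en-1-yl)-4-(prop-2-en-1-yloxy)phenyl]-3-[(2R,3R)-3-hydroxy-2-[2-(triethylsilyloxy)propan-2-yl]-2,3-dihydro-1-benzofuran-5-yl]prop-2-en-1-one, via aldol adduct 19 (not isolated)
Conditions: KOH (10 equiv, aqueous), EtOH, 0 °C to rt; neutralised with aqueous NH4Cl at 0 °C
Reagents that add atoms: none
Why: In the Claisen–Schmidt condensation the potassium enolate of the methyl ketone adds to the non-enolisable aldehyde and the aldol loses water by an E1cB elimination to give the conjugated E enone (thermodynamic geometry), the free hydroxyls being present only as inert alkoxides and the allyl and TES ethers being stable to KOH at room temperature.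

Step 14
Reactants: 20 (E)-1-[2-hydroxy-3-(3-methylbut-2-en-1-yl)-4-(prop-2-en-1-yloxy)phenyl]-3-[(2R,3R)-3-hydroxy-2-[2-(triethylsilyloxy)propan-2-yl]-2,3-dihydro-1-benzofuran-5-yl]prop-2-en-1-one
Product: 21 (E)-1-[2-hydroxy-3-(3-methylbut-2-en-1-yl)-4-(prop-2-en-1-yloxy)phenyl]-3-[(2R,3R)-3-hydroxy-2-(2-hydroxypropan-2-yl)-2,3-dihydro-1-benzofuran-5-yl]prop-2-en-1-one
Conditions: TBAF (3 equiv), AcOH (3 equiv), THF, 0 °C to rt
Reagents that add atoms: none
Why: Fluoride-mediated desilylation cleaves the tertiary TES ether, and buffering with AcOH keeps the medium near neutral so that the 2'-hydroxychalcone is not cyclised to a flavanone and the benzylic alcohol sees no strong acid.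

Step 15
Reactants: 21 (E)-1-[2-hydroxy-3-(3-methylbut-2-en-1-yl)-4-(prop-2-en-1-yloxy)phenyl]-3-[(2R,3R)-3-hydroxy-2-(2-hydroxypropan-2-yl)-2,3-dihydro-1-benzofuran-5-yl]prop-2-en-1-one
Product: 22 paratocarpin G, (E)-1-[2,4-dihydroxy-3-(3-methylbut-2-en-1-yl)phenyl]-3-[(2R,3R)-3-hydroxy-2-(2-hydroxypropan-2-yl)-2,3-dihydro-1-benzofuran-5-yl]prop-2-en-1-one
Conditions: Pd(PPh3)4 (5 mol%), morpholine (3 equiv), THF, rt
Reagents that add atoms: none
Why: In this Tsuji–Trost-type deallylation zerovalent palladium ionises the aryl allyl ether to a π-allyl complex that morpholine captures, which should free the 4'-phenol under nearly neutral conditions that leave the enone, the prenyl group and the acid-sensitive benzylic alcohol unchanged.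

**Compound list**

1 | methyl 2-(2-hydroxyphenyl)acetate | COC(=O)Cc1ccccc1O | starting material
2 | methyl 2-(5-bromo-2-hydroxyphenyl)acetate | COC(=O)Cc1cc(Br)ccc1O | intermediate
3 | 2,2-dimethyloxirane | CC1(C)CO1 | starting material
4 | methyl 2-[5-bromo-2-(2-hydroxy-2-methylpropoxy)phenyl]acetate | COC(=O)Cc1cc(Br)ccc1OCC(C)(C)O | intermediate
5 | methyl 2-[5-bromo-2-(2-methyl-2-triethylsilyloxypropoxy)phenyl]acetate | COC(=O)Cc1cc(Br)ccc1OCC(C)(C)O[Si](CC)(CC)CC | intermediate
6 | methyl 2-[5-bromo-2-(2-methyl-2-triethylsilyloxypropoxy)phenyl]-2-diazoacetate | COC(=O)C(=[N+]=[N-])c1cc(Br)ccc1OCC(C)(C)O[Si](CC)(CC)CC | intermediate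
7 | methyl (2R,3S)-5-bromo-2-[2-(triethylsilyloxy)propan-2-yl]-2,3-dihydro-1-benzofuran-3-carboxylate (cis) | Brc1ccc2c(c1)[C@H](C(=O)OC)[C@H](C(C)(C)O[Si](CC)(CC)CC)O2 | intermediate
8 | methyl (2R,3R)-5-bromo-2-[2-(triethylsilyloxy)propan-2-yl]-2,3-dihydro-1-benzofuran-3-carboxylate (trans) | Brc1ccc2c(c1)[C@@H](C(=O)OC)[C@H](C(C)(C)O[Si](CC)(CC)CC)O2 | intermediate
9 | (2R,3R)-5-bromo-N-methoxy-N-methyl-2-[2-(triethylsilyloxy)propan-2-yl]-2,3-dihydro-1-benzofuran-3-carboxamide (not isolated) | Brc1ccc2c(c1)[C@@H](C(=O)N(C)OC)[C@H](C(C)(C)O[Si](CC)(CC)CC)O2 | intermediate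
10 | 1-[(2R,3R)-5-bromo-2-[2-(triethylsilyloxy)propan-2-yl]-2,3-dihydro-1-benzofuran-3-yl]ethanone | Brc1ccc2c(c1)[C@@H](C(C)=O)[C@H](C(C)(C)O[Si](CC)(CC)CC)O2 | intermediate
11 | (2R,3R)-5-bromo-2-[2-(triethylsilyloxy)propan-2-yl]-2,3-dihydro-1-benzofuran-3-yl acetate | Brc1ccc2c(c1)[C@@H](OC(C)=O)[C@H](C(C)(C)O[Si](CC)(CC)CC)O2 | intermediate
12 | (2R,3R)-5-bromo-2-[2-(triethylsilyloxy)propan-2-yl]-2,3-dihydro-1-benzofuran-3-ol | Brc1ccc2c(c1)[C@@H](O)[C@H](C(C)(C)O[Si](CC)(CC)CC)O2 | intermediate
13 | lithium (2R,3R)-5-lithio-2-[2-(triethylsilyloxy)propan-2-yl]-2,3-dihydro-1-benzofuran-3-olate (not isolated) | [Li]c1ccc2c(c1)[C@@H](O[Li])[C@H](C(C)(C)O[Si](CC)(CC)CC)O2 | intermediate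
14 | (2R,3R)-3-hydroxy-2-[2-(triethylsilyloxy)propan-2-yl]-2,3-dihydro-1-benzofuran-5-carbaldehyde | O=Cc1ccc2c(c1)[C@@H](O)[C@H](C(C)(C)O[Si](CC)(CC)CC)O2 | intermediate
15 | 1-(2,4-dihydroxyphenyl)ethanone | CC(=O)c1ccc(O)cc1O | starting material
16 | 1-bromo-3-methylbut-2-ene | CC(C)=CCBr | starting material
17 | 1-[2,4-dihydroxy-3-(3-methylbut-2-en-1-yl)phenyl]ethanone | CC(=O)c1ccc(O)c(CC=C(C)C)c1O | intermediate
18 | 1-[2-hydroxy-3-(3-methylbut-2-en-1-yl)-4-(prop-2-en-1-yloxy)phenyl]ethanone | CC(=O)c1ccc(OCC=C)c(CC=C(C)C)c1O | intermediate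
19 | 3-hydroxy-1-[2-hydroxy-3-(3-methylbut-2-en-1-yl)-4-(prop-2-en-1-yloxy)phenyl]-3-[(2R,3R)-3-hydroxy-2-[2-(triethylsilyloxy)propan-2-yl]-2,3-dihydro-1-benzofuran-5-yl]propan-1-one (both carbinol epimers; not isolated) | CC(C)=CCc1c(OCC=C)ccc(C(=O)CC(O)c2ccc3c(c2)[C@@H](O)[C@H](C(C)(C)O[Si](CC)(CC)CC)O3)c1O | intermediate
20 | (E)-1-[2-hydroxy-3-(3-methylbut-2-en-1-yl)-4-(prop-2-en-1-yloxy)phenyl]-3-[(2R,3R)-3-hydroxy-2-[2-(triethylsilyloxy)propan-2-yl]-2,3-dihydro-1-benzofuran-5-yl]prop-2-en-1-one | CC(C)=CCc1c(OCC=C)ccc(C(=O)/C=C/c2ccc3c(c2)[C@@H](O)[C@H](C(C)(C)O[Si](CC)(CC)CC)O3)c1O | intermediate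
21 | (E)-1-[2-hydroxy-3-(3-methylbut-2-en-1-yl)-4-(prop-2-en-1-yloxy)phenyl]-3-[(2R,3R)-3-hydroxy-2-(2-hydroxypropan-2-yl)-2,3-dihydro-1-benzofuran-5-yl]prop-2-en-1-one | CC(C)=CCc1c(OCC=C)ccc(C(=O)/C=C/c2ccc3c(c2)[C@@H](O)[C@H](C(C)(C)O)O3)c1O | intermediate
22 | paratocarpin G, (E)-1-[2,4-dihydroxy-3-(3-methylbut-2-en-1-yl)phenyl]-3-[(2R,3R)-3-hydroxy-2-(2-hydroxypropan-2-yl)-2,3-dihydro-1-benzofuran-5-yl]prop-2-en-1-one | CC(C)=CCc1c(O)ccc(C(=O)/C=C/c2ccc3c(c2)[C@@H](O)[C@H](C(C)(C)O)O3)c1O | target

**Step count**

Total: 15 steps. Longest linear sequence: 13 steps (steps 1–10, then 13, 14 and 15); the ring A branch is steps 11 and 12.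

**Steps most likely to fail**

Step 5. The chiral carboxylate pocket may tell the two hydrogens of the hindered OCH2 group apart only poorly, so that C2 forms with low enantiomeric purity, and insertion next to the quaternary silyloxy-bearing carbon may be slow enough for carbene dimerisation to compete. The fallback replaces catalyst control by a covalently bound auxiliary and separation of diastereomers. Setting out from 5, LiOH in THF/H2O should give the arylacetic acid F1. DCC and DMAP couple it with 2-hydroxy-1-(pyrrolidin-1-yl)propan-1-one (one enantiomer, whichever favours the 2R dihydrobenzofuran) to the lactamide ester F2. Diazo transfer (p-ABSA, DBU) gives the diazo lactamide ester F3. Insertion under Rh2(OAc)4 in CH2Cl2, followed by DBU equilibration of C3 to trans, should leave two diastereomers, from which the (2R,3R) dihydrobenzofuran lactamide ester F4 is separated by chromatography or crystallisation. NaOMe in MeOH then exchanges the auxiliary for methoxide, and the route is rejoined at 8. Which series the auxiliary favours is to be established on the first run.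

Step 8. Peracid addition to the hindered ketone may be slow, and the oxygen on C2 may lower the migratory aptitude of C3, so that oxygen insertion stalls or the silyl ether is lost on long exposure. The fallback is a radical decarboxylative hydroxylation in place of the acyl-to-oxygen migration. Setting out from 8, LiOH in THF/H2O should give the trans carboxylic acid F5. N-hydroxypyridine-2-thione and DCC convert it into the Barton ester F6. Irradiation under O2 with t-BuSH should give the trans hydroperoxide F7, the benzylic radical being trapped on the face away from the bulky C2 substituent. P(OMe)3 reduces F7 to the alcohol, and the route is rejoined at 12, with steps 7 to 9 bypassed.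

Step 11. The alkylation may spread over C3, C5 and the phenolic oxygens and go on to dialkylation, leaving little of the 3-prenyl isomer. The fallback delivers the prenyl group by a sigmatropic shift. Setting out from 15, 3-chloro-3-methylbut-1-yne with K2CO3, KI and CuI in acetone should alkylate the 4-hydroxyl to the dimethylpropargyl ether F7a, written below as F8. Semihydrogenation over Pd on CaCO3 poisoned with Pb(OAc)2 (H2, quinoline) gives the 1,1-dimethylallyl ether F9. Heating F9 in N,N-diethylaniline at about 150 °C should bring about the aromatic Claisen rearrangement to C3, the position between the two oxygens, and the route is rejoined at 17.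

In the step 11 fallback the dimethylpropargyl ether is 1-[2-hydroxy-4-(2-methylbut-3-yn-2-yloxy)phenyl]ethanone F8.

**Further compounds**

F1 | step 5 | 2-[5-bromo-2-(2-methyl-2-triethylsilyloxypropoxy)phenyl]acetic acid | OC(=O)Cc1cc(Br)ccc1OCC(C)(C)O[Si](CC)(CC)CC
F2 | step 5 | 1-oxo-1-(pyrrolidin-1-yl)propan-2-yl 2-[5-bromo-2-(2-methyl-2-triethylsilyloxypropoxy)phenyl]acetate (hand of the lactamide auxiliary not drawn in F2–F4) | CC(OC(=O)Cc1cc(Br)ccc1OCC(C)(C)O[Si](CC)(CC)CC)C(=O)N1CCCC1
F3 | step 5 | 1-oxo-1-(pyrrolidin-1-yl)propan-2-yl 2-[5-bromo-2-(2-methyl-2-triethylsilyloxypropoxy)phenyl]-2-diazoacetate | CC(OC(=O)C(=[N+]=[N-])c1cc(Br)ccc1OCC(C)(C)O[Si](CC)(CC)CC)C(=O)N1CCCC1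
F4 | step 5 | 1-oxo-1-(pyrrolidin-1-yl)propan-2-yl (2R,3R)-5-bromo-2-[2-(triethylsilyloxy)propan-2-yl]-2,3-dihydro-1-benzofuran-3-carboxylate | Brc1ccc2c(c1)[C@@H](C(=O)OC(C)C(=O)N1CCCC1)[C@H](C(C)(C)O[Si](CC)(CC)CC)O2
F5 | step 8 | (2R,3R)-5-bromo-2-[2-(triethylsilyloxy)propan-2-yl]-2,3-dihydro-1-benzofuran-3-carboxylic acid | Brc1ccc2c(c1)[C@@H](C(=O)O)[C@H](C(C)(C)O[Si](CC)(CC)CC)O2
F6 | step 8 | 2-thioxopyridin-1(2H)-yl (2R,3R)-5-bromo-2-[2-(triethylsilyloxy)propan-2-yl]-2,3-dihydro-1-benzofuran-3-carboxylate | Brc1ccc2c(c1)[C@@H](C(=O)ON1C=CC=CC1=S)[C@H](C(C)(C)O[Si](CC)(CC)CC)O2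
F7 | step 8 | (2R,3R)-5-bromo-3-hydroperoxy-2-[2-(triethylsilyloxy)propan-2-yl]-2,3-dihydro-1-benzofuran | Brc1ccc2c(c1)[C@@H](OO)[C@H](C(C)(C)O[Si](CC)(CC)CC)O2
F8 | step 11 | 1-[2-hydroxy-4-(2-methylbut-3-yn-2-yloxy)phenyl]ethanone | CC(=O)c1ccc(OC(C)(C)C#C)cc1O
F9 | step 11 | 1-[2-hydroxy-4-(2-methylbut-3-en-2-yloxy)phenyl]ethanone | CC(=O)c1ccc(OC(C)(C)C=C)cc1O
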